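**Plan**
- Retrosynthesis: after the protecting groups are removed, the acacetin pyranone is cut at O1–C2 and C4–C4a (carbonylative annulation of an ortho-iodophenol with 4-ethynylanisole and CO). The apigenin pyranone is cut at O1''–C2'' and C4''–C4a'' (formylation, acetylide addition, oxidation, oxa-Michael closure).
- Ring A of the apigenin half is then opened at C8''–C8a'', C6''–C7'' and C4a''–C8a'' into 3-ethoxycyclobut-2-en-1-one and an aryl siloxyalkyne. The siloxyalkyne goes back through the ynolate and the terminal alkyne to 2,4,6-trihydroxybenzaldehyde.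
- Enabling feature: in ring A of the apigenin half, C8'' carries C6 of the other half between the oxygenated carbons C8a'' and C7'', and C5'' is oxygenated too. A cyclobutenone–siloxyalkyne benzannulation gives exactly this pattern, with the C8a'' oxygen as the only free hydroxyl.
- Forward order: ring A of the acacetin half is bought; ring A of the apigenin half grows on it, so the crowded C6–C8'' bond is never made by coupling. Then follow the apigenin pyranone, the acacetin pyranone and deprotection.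
- Stereochemistry: the target has no stereocentre; the C6–C8'' axis carries no descriptor and forms as a racemate.

Key step: step 5

Remark: the target SMILES gives no configuration for the hindered C6–C8'' axis, so it is treated as unspecified. Locants without primes or with one prime belong to the acacetin half, double- and triple-primed locants to the apigenin half.

**Route**

Step 1
Reactants: 1 2,4,6-trihydroxybenzaldehyde
Product: 2 2,6-dihydroxy-4-(methoxymethoxy)benzaldehyde
Conditions: MOMCl (1.05 equiv), i-Pr2NEt (1.2 equiv), THF, 0 °C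
Reagents that add atoms: chloromethyl methyl ether, COCCl
Why: O-alkylation of a phenol (MOM ether formation) in which the hydroxyl para to the formyl group, the most acidic one and the only one never held in the hydrogen bond to the carbonyl oxygen, should react first with one equivalent of the chloride.

Step 2
Reactants: 2 2,6-dihydroxy-4-(methoxymethoxy)benzaldehyde
Product: 3 2,6-bis(benzyloxy)-4-(methoxymethoxy)benzaldehyde
Conditions: BnBr (2.5 equiv), K2CO3, DMF, 60 °C
Reagents that add atoms: benzyl bromide, BrCc1ccccc1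
Why: Williamson ether synthesis on the two remaining phenols, which are alkylated on oxygen as their potassium salts in warm DMF while the MOM acetal is inert to base.

Step 3
Reactants: 3 2,6-bis(benzyloxy)-4-(methoxymethoxy)benzaldehyde
Product: 4 1,3-bis(benzyloxy)-2-ethynyl-5-(methoxymethoxy)benzene
Conditions: dimethyl (1-diazo-2-oxopropyl)phosphonate, K2CO3, MeOH/THF, rt
Reagents that add atoms: dimethyl (1-diazo-2-oxopropyl)phosphonate, COP(=O)(OC)C(=[N+]=[N-])C(C)=O
Why: Seyferth–Gilbert homologation in the Ohira–Bestmann form turns an aryl aldehyde into the terminal alkyne in one operation under mild carbonate base that leaves benzyl and MOM ethers untouched.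

Step 4
Reactants: 4 1,3-bis(benzyloxy)-2-ethynyl-5-(methoxymethoxy)benzene
Product: 7 {[2,6-bis(benzyloxy)-4-(methoxymethoxy)phenyl]ethynyloxy}triisopropylsilane, via lithium acetylide 5 (not isolated), via lithium ynolate 6 (not isolated)
Conditions: LiN(SiMe3)2, THF, −78 °C; LiOOt-Bu (from t-BuOOH and LiN(SiMe3)2), −78 → 0 °C; TIPSCl, −78 °C → rt; chromatography on Et3N-deactivated silica
Reagents that add atoms: tert-butyl hydroperoxide, CC(C)(C)OO; chlorotriisopropylsilane, CC(C)[Si](Cl)(C(C)C)C(C)C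
Why: Julia ynolate synthesis, in which lithium tert-butyl peroxide transfers oxygen to the lithium acetylide and the bulky silyl chloride then traps the ynolate on oxygen as the silyl ynol ether.

Step 5
Reactants: 7 {[2,6-bis(benzyloxy)-4-(methoxymethoxy)phenyl]ethynyloxy}triisopropylsilane; 8 3-ethoxycyclobut-2-en-1-one
Product: 13 2',6'-bis(benzyloxy)-4-ethoxy-4'-(methoxymethoxy)-6-[(triisopropylsilyl)oxy]biphenyl-2-ol, via vinylketene 9 (not isolated), via vinylcyclobutenone 10 (not isolated), via dienylketene 11 (not isolated), via cyclohexadienone 12 (not isolated)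
Conditions: 8 (1.5 equiv), toluene, 80 → 110 °C, sealed tube
Reagents that add atoms: none
Why: This is a Danheiser benzannulation of a cyclobutenone with a siloxyalkyne, a known reaction type: reversible 4π electrocyclic opening of 8 gives vinylketene 9, whose ketene C=C adds (2+2) to the electron-rich alkyne of 7 to give cyclobutenone 10, and 4π opening of 10 gives dienylketene 11. Ring A of the apigenin half then closes by thermal 6π electrocyclisation of 11 (disrotatory, C8a'' to C4a''), and tautomerisation of cyclohexadienone 12 to the phenol should make the cascade irreversible. The cycloaddition forms C8''–C8a'' and C6''–C7'', the electrocyclisation re-forms C4a''–C8a'', and no stereocentre arises. The one selectivity required is the regiochemistry of the (2+2) event: the siloxy group polarises the alkyne so that its aryl-bearing carbon is the nucleophile and bonds to the ketene carbonyl carbon, which places the aryl group between the new hydroxyl (C8a'') and the siloxy group (C7'') and the ethoxy group at C5''. The two ortho benzyloxy groups crowd that alkyne carbon but also raise its nucleophilicity, and because the aryl–alkyne bond is simply carried into the new ring, the tetra-ortho-substituted biaryl arises without any cross-coupling. MOM, benzyl and silyl ethers should be inert to neutral heating in toluene.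

Step 6
Reactants: 13 2',6'-bis(benzyloxy)-4-ethoxy-4'-(methoxymethoxy)-6-[(triisopropylsilyl)oxy]biphenyl-2-ol
Product: 15 2',6'-bis(benzyloxy)-4-ethoxy-2-hydroxy-4'-(methoxymethoxy)-6-[(triisopropylsilyl)oxy]biphenyl-3-carbaldehyde, via hydroxymethylphenol 14 (not isolated)
Conditions: MgCl2, Et3N, (CH2O)n, MeCN, reflux
Reagents that add atoms: paraformaldehyde (as formaldehyde), C=O
Why: Magnesium-mediated ortho-formylation of a phenol (Casnati–Skattebøl), in which the magnesium phenoxide delivers formaldehyde only to the single free ortho carbon C4a'' and a second formaldehyde oxidises the hydroxymethyl intermediate 14 by hydride transfer, so that C6'' stays untouched.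

Step 7
Reactants: 15 2',6'-bis(benzyloxy)-4-ethoxy-2-hydroxy-4'-(methoxymethoxy)-6-[(triisopropylsilyl)oxy]biphenyl-3-carbaldehyde; 16 1-(benzyloxy)-4-ethynylbenzene
Product: 18 2',6'-bis(benzyloxy)-3-{3-[4-(benzyloxy)phenyl]-1-hydroxyprop-2-yn-1-yl}-4-ethoxy-4'-(methoxymethoxy)-6-[(triisopropylsilyl)oxy]biphenyl-2-ol (racemic), via lithium acetylide 17 (not isolated)
Conditions: 16 (3 equiv), n-BuLi (3 equiv), THF, −78 °C; then 15, −78 → 0 °C; aq. NH4Cl
Reagents that add atoms: none
Why: 1,2-addition of a lithium acetylide to an aldehyde, in which the first equivalent only deprotonates the phenol and the excess adds to the lithium-chelated formyl group; the carbinol centre forms without control as a racemate and is erased in step 8.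

Step 8
Reactants: 18 2',6'-bis(benzyloxy)-3-{3-[4-(benzyloxy)phenyl]-1-hydroxyprop-2-yn-1-yl}-4-ethoxy-4'-(methoxymethoxy)-6-[(triisopropylsilyl)oxy]biphenyl-2-ol
Product: 19 1-{2',6'-bis(benzyloxy)-4-ethoxy-2-hydroxy-4'-(methoxymethoxy)-6-[(triisopropylsilyl)oxy]biphenyl-3-yl}-3-[4-(benzyloxy)phenyl]prop-2-yn-1-one
Conditions: MnO2 (activated, excess), CH2Cl2, rt
Reagents that add atoms: none
Why: Manganese dioxide oxidation of a benzylic-propargylic alcohol, selective and neutral, which should avoid acid-induced ionisation of the electron-rich carbinol to an ortho-quinone methide.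

Step 9
Reactants: 19 1-{2',6'-bis(benzyloxy)-4-ethoxy-2-hydroxy-4'-(methoxymethoxy)-6-[(triisopropylsilyl)oxy]biphenyl-3-yl}-3-[4-(benzyloxy)phenyl]prop-2-yn-1-one
Product: 20 8-[2,6-bis(benzyloxy)-4-(methoxymethoxy)phenyl]-2-[4-(benzyloxy)phenyl]-5-ethoxy-7-[(triisopropylsilyl)oxy]-4H-chromen-4-one
Conditions: DMAP (20 mol %), DMF, rt → 40 °C
Reagents that add atoms: none
Why: Intramolecular oxa-Michael addition of the C8a'' phenol to the ynone in the 6-endo-dig mode under nucleophilic amine catalysis, the known way from ortho-hydroxyaryl ynones to flavones rather than aurones, run under neutral aprotic conditions that spare the aryl silyl ether.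

Step 10
Reactants: 20 8-[2,6-bis(benzyloxy)-4-(methoxymethoxy)phenyl]-2-[4-(benzyloxy)phenyl]-5-ethoxy-7-[(triisopropylsilyl)oxy]-4H-chromen-4-one
Product: 21 8-[2,6-bis(benzyloxy)-4-hydroxyphenyl]-2-[4-(benzyloxy)phenyl]-5-ethoxy-7-[(triisopropylsilyl)oxy]-4H-chromen-4-one
Conditions: HCl (1.25 M in MeOH), THF, 40 °C
Reagents that add atoms: none
Why: Acid-catalysed acetal exchange removes the MOM group as dimethoxymethane, while benzyl and ethyl ethers and the hindered aryl silyl ether should withstand dilute acid.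

Step 11
Reactants: 21 8-[2,6-bis(benzyloxy)-4-hydroxyphenyl]-2-[4-(benzyloxy)phenyl]-5-ethoxy-7-[(triisopropylsilyl)oxy]-4H-chromen-4-one
Product: 22 8-[2,6-bis(benzyloxy)-4-hydroxy-3-iodophenyl]-2-[4-(benzyloxy)phenyl]-5-ethoxy-7-[(triisopropylsilyl)oxy]-4H-chromen-4-one (racemic about the biaryl axis)
Conditions: NIS (1.0 equiv), DMF, 0 °C
Reagents that add atoms: N-iodosuccinimide, O=C1CCC(=O)N1I
Why: Electrophilic aromatic iodination of the free phenol ring, by far the most electron-rich ring, whose two ortho positions are equivalent so that one constitutional isomer should form, with one equivalent of reagent at low temperature limiting a second iodination.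

Step 12
Reactants: 22 8-[2,6-bis(benzyloxy)-4-hydroxy-3-iodophenyl]-2-[4-(benzyloxy)phenyl]-5-ethoxy-7-[(triisopropylsilyl)oxy]-4H-chromen-4-one; 23 4-ethynylanisole
Product: 26 5,7-bis(benzyloxy)-6-{2-[4-(benzyloxy)phenyl]-5-ethoxy-4-oxo-7-[(triisopropylsilyl)oxy]-4H-chromen-8-yl}-2-(4-methoxyphenyl)-4H-chromen-4-one, via ynone 24 (not isolated), via enaminone 25 (not isolated)
Conditions: PdCl2(dppf) (5 mol %), CO (20 bar), Et2NH, DMF, 100 °C
Reagents that add atoms: carbon monoxide, [C-]#[O+]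
Why: Palladium-catalysed carbonylative annulation of an ortho-iodophenol with a terminal alkyne, in which oxidative addition to zerovalent palladium, CO insertion and copper-free alkynylation give ynone 24, diethylamine adds to give enaminone 25, and the phenol displaces the amine in a 6-endo addition–elimination that should give the flavone and not the aurone.

Step 13
Reactants: 26 5,7-bis(benzyloxy)-6-{2-[4-(benzyloxy)phenyl]-5-ethoxy-4-oxo-7-[(triisopropylsilyl)oxy]-4H-chromen-8-yl}-2-(4-methoxyphenyl)-4H-chromen-4-one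
Product: 27 5,7-bis(benzyloxy)-6-{2-[4-(benzyloxy)phenyl]-5-ethoxy-7-hydroxy-4-oxo-4H-chromen-8-yl}-2-(4-methoxyphenyl)-4H-chromen-4-one
Conditions: Bu4NF, AcOH, THF, 0 °C
Reagents that add atoms: none
Why: Fluoride-induced cleavage of an aryl silyl ether driven by Si–F bond formation, buffered with acetic acid so that the flavones are not exposed to free phenoxide or basic fluoride.

Step 14
Reactants: 27 5,7-bis(benzyloxy)-6-{2-[4-(benzyloxy)phenyl]-5-ethoxy-7-hydroxy-4-oxo-4H-chromen-8-yl}-2-(4-methoxyphenyl)-4H-chromen-4-one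
Product: 28 5,7-dihydroxy-6-[5,7-dihydroxy-2-(4-hydroxyphenyl)-4-oxo-4H-chromen-8-yl]-2-(4-methoxyphenyl)-4H-chromen-4-one (the target)
Conditions: BCl3 (excess), C6HMe5, CH2Cl2, −78 °C → rt; MeOH, then H2O
Reagents that add atoms: none
Why: Lewis-acid ether cleavage with BCl3, which removes aryl benzyl ethers at low temperature with pentamethylbenzene as a non-basic benzyl-cation scavenger and, on warming, removes the peri ethyl group through its chelate between the C4'' carbonyl and O5'', whereas the unchelated 4'-methyl ether should be left intact.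

**Compound list**

1 | 2,4,6-trihydroxybenzaldehyde | O=Cc1c(O)cc(O)cc1O | starting material
2 | 2,6-dihydroxy-4-(methoxymethoxy)benzaldehyde | O=Cc1c(O)cc(OCOC)cc1O | intermediate
3 | 2,6-bis(benzyloxy)-4-(methoxymethoxy)benzaldehyde | O=Cc1c(OCc2ccccc2)cc(OCOC)cc1OCc1ccccc1 | intermediate
4 | 1,3-bis(benzyloxy)-2-ethynyl-5-(methoxymethoxy)benzene | C#Cc1c(OCc2ccccc2)cc(OCOC)cc1OCc1ccccc1 | intermediate
5 | lithium [2,6-bis(benzyloxy)-4-(methoxymethoxy)phenyl]acetylide (formed in the flask) | [Li+].[C-]#Cc1c(OCc2ccccc2)cc(OCOC)cc1OCc1ccccc1 | intermediate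
6 | lithium [2,6-bis(benzyloxy)-4-(methoxymethoxy)phenyl]ethynolate (formed in the flask) | [Li+].[O-]C#Cc1c(OCc2ccccc2)cc(OCOC)cc1OCc1ccccc1 | intermediate
7 | {[2,6-bis(benzyloxy)-4-(methoxymethoxy)phenyl]ethynyloxy}triisopropylsilane | CC(C)[Si](OC#Cc1c(OCc2ccccc2)cc(OCOC)cc1OCc1ccccc1)(C(C)C)C(C)C | intermediate
8 | 3-ethoxycyclobut-2-en-1-one | CCOC1=CC(=O)C1 | starting material
9 | 3-ethoxybuta-1,3-dien-1-one (vinylketene, formed in the flask) | C=C(OCC)C=C=O | intermediate
10 | 2-[2,6-bis(benzyloxy)-4-(methoxymethoxy)phenyl]-4-(1-ethoxyethenyl)-3-[(triisopropylsilyl)oxy]cyclobut-2-en-1-one (racemic, formed in the flask) | CCOC(=C)C1C(=O)C(c2c(OCc3ccccc3)cc(OCOC)cc2OCc2ccccc2)=C1O[Si](C(C)C)(C(C)C)C(C)C | intermediate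
11 | 2-[2,6-bis(benzyloxy)-4-(methoxymethoxy)phenyl]-5-ethoxy-3-[(triisopropylsilyl)oxy]hexa-1,3,5-trien-1-one, ketene carbon and ethoxyvinyl group cis on the central double bond (formed in the flask) | CCOC(=C)/C=C(O[Si](C(C)C)(C(C)C)C(C)C)\C(=C=O)c1c(OCc2ccccc2)cc(OCOC)cc1OCc1ccccc1 | intermediate
12 | 2-[2,6-bis(benzyloxy)-4-(methoxymethoxy)phenyl]-5-ethoxy-3-[(triisopropylsilyl)oxy]cyclohexa-2,4-dien-1-one (formed in the flask) | O=C1CC(OCC)=CC(O[Si](C(C)C)(C(C)C)C(C)C)=C1c1c(OCc2ccccc2)cc(OCOC)cc1OCc1ccccc1 | intermediate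
13 | 2',6'-bis(benzyloxy)-4-ethoxy-4'-(methoxymethoxy)-6-[(triisopropylsilyl)oxy]biphenyl-2-ol | CCOc1cc(O)c(-c2c(OCc3ccccc3)cc(OCOC)cc2OCc2ccccc2)c(O[Si](C(C)C)(C(C)C)C(C)C)c1 | intermediate
14 | 2',6'-bis(benzyloxy)-4-ethoxy-3-(hydroxymethyl)-4'-(methoxymethoxy)-6-[(triisopropylsilyl)oxy]biphenyl-2-ol (formed in the flask) | CCOc1cc(O[Si](C(C)C)(C(C)C)C(C)C)c(-c2c(OCc3ccccc3)cc(OCOC)cc2OCc2ccccc2)c(O)c1CO | intermediate
15 | 2',6'-bis(benzyloxy)-4-ethoxy-2-hydroxy-4'-(methoxymethoxy)-6-[(triisopropylsilyl)oxy]biphenyl-3-carbaldehyde | CCOc1cc(O[Si](C(C)C)(C(C)C)C(C)C)c(-c2c(OCc3ccccc3)cc(OCOC)cc2OCc2ccccc2)c(O)c1C=O | intermediate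
16 | 1-(benzyloxy)-4-ethynylbenzene | C#Cc1ccc(OCc2ccccc2)cc1 | starting material
17 | lithium [4-(benzyloxy)phenyl]acetylide (formed in the flask) | [Li+].[C-]#Cc1ccc(OCc2ccccc2)cc1 | intermediate
18 | 2',6'-bis(benzyloxy)-3-{3-[4-(benzyloxy)phenyl]-1-hydroxyprop-2-yn-1-yl}-4-ethoxy-4'-(methoxymethoxy)-6-[(triisopropylsilyl)oxy]biphenyl-2-ol (racemic) | CCOc1cc(O[Si](C(C)C)(C(C)C)C(C)C)c(-c2c(OCc3ccccc3)cc(OCOC)cc2OCc2ccccc2)c(O)c1C(O)C#Cc1ccc(OCc2ccccc2)cc1 | intermediate
19 | 1-{2',6'-bis(benzyloxy)-4-ethoxy-2-hydroxy-4'-(methoxymethoxy)-6-[(triisopropylsilyl)oxy]biphenyl-3-yl}-3-[4-(benzyloxy)phenyl]prop-2-yn-1-one | CCOc1cc(O[Si](C(C)C)(C(C)C)C(C)C)c(-c2c(OCc3ccccc3)cc(OCOC)cc2OCc2ccccc2)c(O)c1C(=O)C#Cc1ccc(OCc2ccccc2)cc1 | intermediate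
20 | 8-[2,6-bis(benzyloxy)-4-(methoxymethoxy)phenyl]-2-[4-(benzyloxy)phenyl]-5-ethoxy-7-[(triisopropylsilyl)oxy]-4H-chromen-4-one | CCOc1cc(O[Si](C(C)C)(C(C)C)C(C)C)c(-c2c(OCc3ccccc3)cc(OCOC)cc2OCc2ccccc2)c2oc(-c3ccc(OCc4ccccc4)cc3)cc(=O)c12 | intermediate
21 | 8-[2,6-bis(benzyloxy)-4-hydroxyphenyl]-2-[4-(benzyloxy)phenyl]-5-ethoxy-7-[(triisopropylsilyl)oxy]-4H-chromen-4-one | CCOc1cc(O[Si](C(C)C)(C(C)C)C(C)C)c(-c2c(OCc3ccccc3)cc(O)cc2OCc2ccccc2)c2oc(-c3ccc(OCc4ccccc4)cc3)cc(=O)c12 | intermediate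
22 | 8-[2,6-bis(benzyloxy)-4-hydroxy-3-iodophenyl]-2-[4-(benzyloxy)phenyl]-5-ethoxy-7-[(triisopropylsilyl)oxy]-4H-chromen-4-one (racemic about the axis) | CCOc1cc(O[Si](C(C)C)(C(C)C)C(C)C)c(-c2c(OCc3ccccc3)c(I)c(O)cc2OCc2ccccc2)c2oc(-c3ccc(OCc4ccccc4)cc3)cc(=O)c12 | intermediate
23 | 4-ethynylanisole | COc1ccc(C#C)cc1 | starting material
24 | 8-{2,6-bis(benzyloxy)-4-hydroxy-3-[3-(4-methoxyphenyl)prop-2-ynoyl]phenyl}-2-[4-(benzyloxy)phenyl]-5-ethoxy-7-[(triisopropylsilyl)oxy]-4H-chromen-4-one (formed in the flask) | CCOc1cc(O[Si](C(C)C)(C(C)C)C(C)C)c(-c2c(OCc3ccccc3)c(C(=O)C#Cc3ccc(OC)cc3)c(O)cc2OCc2ccccc2)c2oc(-c3ccc(OCc4ccccc4)cc3)cc(=O)c12 | intermediate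
25 | 8-{2,6-bis(benzyloxy)-3-[3-(diethylamino)-3-(4-methoxyphenyl)prop-2-enoyl]-4-hydroxyphenyl}-2-[4-(benzyloxy)phenyl]-5-ethoxy-7-[(triisopropylsilyl)oxy]-4H-chromen-4-one (double-bond geometry not fixed, formed in the flask) | CCOc1cc(O[Si](C(C)C)(C(C)C)C(C)C)c(-c2c(OCc3ccccc3)c(C(=O)C=C(N(CC)CC)c3ccc(OC)cc3)c(O)cc2OCc2ccccc2)c2oc(-c3ccc(OCc4ccccc4)cc3)cc(=O)c12 | intermediate
26 | 5,7-bis(benzyloxy)-6-{2-[4-(benzyloxy)phenyl]-5-ethoxy-4-oxo-7-[(triisopropylsilyl)oxy]-4H-chromen-8-yl}-2-(4-methoxyphenyl)-4H-chromen-4-one | CCOc1cc(O[Si](C(C)C)(C(C)C)C(C)C)c(-c2c(OCc3ccccc3)c3c(=O)cc(-c4ccc(OC)cc4)oc3cc2OCc2ccccc2)c2oc(-c3ccc(OCc4ccccc4)cc3)cc(=O)c12 | intermediate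
27 | 5,7-bis(benzyloxy)-6-{2-[4-(benzyloxy)phenyl]-5-ethoxy-7-hydroxy-4-oxo-4H-chromen-8-yl}-2-(4-methoxyphenyl)-4H-chromen-4-one | CCOc1cc(O)c(-c2c(OCc3ccccc3)c3c(=O)cc(-c4ccc(OC)cc4)oc3cc2OCc2ccccc2)c2oc(-c3ccc(OCc4ccccc4)cc3)cc(=O)c12 | intermediate
28 | 5,7-dihydroxy-6-[5,7-dihydroxy-2-(4-hydroxyphenyl)-4-oxo-4H-chromen-8-yl]-2-(4-methoxyphenyl)-4H-chromen-4-one (CNP0302154.0) | COc1ccc(-c2cc(=O)c3c(O)c(-c4c(O)cc(O)c5c(=O)cc(-c6ccc(O)cc6)oc45)c(O)cc3o2)cc1 | target

**Step count**

Total: 14 steps. Longest linear sequence: 14 steps (1 to 28); compounds 8, 16 and 23 are bought and enter at steps 5, 7 and 12.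

**Steps most likely to fail**

Step 5. The vinylogous-ester stabilisation of 8 may push its ring opening to temperatures at which the siloxyalkyne decays (silyl shift to a silylketene) or the vinylketene oligomerises before it is caught at the crowded aryl-bearing alkyne carbon. The fallback generates the same vinylketene 9 at room temperature by 1,4-dehydrochlorination instead of by electrocyclic opening. Commercial ethyl (E)-3-ethoxybut-2-enoate would be saponified (KOH, aqueous EtOH) to (E)-3-ethoxybut-2-enoic acid F1 and converted with oxalyl chloride and catalytic DMF into (E)-3-ethoxybut-2-enoyl chloride F2. Slow addition of F2 to 7 and Et3N in CH2Cl2 at room temperature should give 9 and, by the same (2+2) cycloaddition, cyclobutenone 10; brief heating of 10 in toluene then runs the 4π opening and 6π closure. The fallback sets out from 7 and returns to the route at 13.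

Step 12. Oxidative addition at the electron-rich carbon–iodine bond flanked by two oxygens may be slow, and direct alkynylation (leading to a benzofuran), aminocarbonylation to the diethylamide or 5-exo closure to the aurone may compete. Partial loss of the C7'' silyl ether in hot amine would be harmless because step 13 removes it. The fallback sets out from 21 and builds the second pyranone without palladium or CO, by the sequence already used for the first:
- Magnesium-mediated ortho-formylation (MgCl2, Et3N, paraformaldehyde) should pass through 8-[2,6-bis(benzyloxy)-4-hydroxy-3-(hydroxymethyl)phenyl]-2-[4-(benzyloxy)phenyl]-5-ethoxy-7-[(triisopropylsilyl)oxy]-4H-chromen-4-one F3 to 2,4-bis(benzyloxy)-3-{2-[4-(benzyloxy)phenyl]-5-ethoxy-4-oxo-7-[(triisopropylsilyl)oxy]-4H-chromen-8-yl}-6-hydroxybenzaldehyde F4.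
- Lithium (4-methoxyphenyl)acetylide F5, made from 23 and n-BuLi, would add at −78 °C to the aldehyde, which is far more electrophilic than the chromone carbonyl, to give 8-{2,6-bis(benzyloxy)-4-hydroxy-3-[1-hydroxy-3-(4-methoxyphenyl)prop-2-yn-1-yl]phenyl}-2-[4-(benzyloxy)phenyl]-5-ethoxy-7-[(triisopropylsilyl)oxy]-4H-chromen-4-one F6.
- MnO2 would oxidise F6 to ynone 24, and DMAP in DMF would close it to 26, where the route is rejoined.

Step 4. Oxygen transfer from the peroxide to the hindered, electron-rich acetylide may be incomplete, and the ynolate or the silyl ynol ether may hydrolyse during work-up. The fallback reaches the same ynolate by a Kowalski rearrangement, setting out from 3: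
- LiCHBr2 (from CH2Br2 and LiN(i-Pr)2, THF, −78 °C) would add to the aldehyde to give 1-[2,6-bis(benzyloxy)-4-(methoxymethoxy)phenyl]-2,2-dibromoethan-1-ol F7.
- Dess–Martin periodinane would oxidise it to 1-[2,6-bis(benzyloxy)-4-(methoxymethoxy)phenyl]-2,2-dibromoethan-1-one F8.
- LiN(SiMe3)2 would convert F8 into lithium 1-[2,6-bis(benzyloxy)-4-(methoxymethoxy)phenyl]-2,2-dibromoethen-1-olate F9.
- n-BuLi would exchange one bromine of F9, and the carbenoid should rearrange with 1,2-aryl shift to lithium ynolate 6; TIPSCl then gives 7, where the route is rejoined.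

Further compounds

F1 | step 5 | (E)-3-ethoxybut-2-enoic acid | CCO/C(C)=C/C(=O)O
F2 | step 5 | (E)-3-ethoxybut-2-enoyl chloride | CCO/C(C)=C/C(=O)Cl
F3 | step 12 | 8-[2,6-bis(benzyloxy)-4-hydroxy-3-(hydroxymethyl)phenyl]-2-[4-(benzyloxy)phenyl]-5-ethoxy-7-[(triisopropylsilyl)oxy]-4H-chromen-4-one | CCOc1cc(O[Si](C(C)C)(C(C)C)C(C)C)c(-c2c(OCc3ccccc3)c(CO)c(O)cc2OCc2ccccc2)c2oc(-c3ccc(OCc4ccccc4)cc3)cc(=O)c12
F4 | step 12 | 2,4-bis(benzyloxy)-3-{2-[4-(benzyloxy)phenyl]-5-ethoxy-4-oxo-7-[(triisopropylsilyl)oxy]-4H-chromen-8-yl}-6-hydroxybenzaldehyde | CCOc1cc(O[Si](C(C)C)(C(C)C)C(C)C)c(-c2c(OCc3ccccc3)c(C=O)c(O)cc2OCc2ccccc2)c2oc(-c3ccc(OCc4ccccc4)cc3)cc(=O)c12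
F5 | step 12 | lithium (4-methoxyphenyl)acetylide | [Li+].[C-]#Cc1ccc(OC)cc1
F6 | step 12 | 8-{2,6-bis(benzyloxy)-4-hydroxy-3-[1-hydroxy-3-(4-methoxyphenyl)prop-2-yn-1-yl]phenyl}-2-[4-(benzyloxy)phenyl]-5-ethoxy-7-[(triisopropylsilyl)oxy]-4H-chromen-4-one (racemic carbinol) | CCOc1cc(O[Si](C(C)C)(C(C)C)C(C)C)c(-c2c(OCc3ccccc3)c(C(O)C#Cc3ccc(OC)cc3)c(O)cc2OCc2ccccc2)c2oc(-c3ccc(OCc4ccccc4)cc3)cc(=O)c12
F7 | step 4 | 1-[2,6-bis(benzyloxy)-4-(methoxymethoxy)phenyl]-2,2-dibromoethan-1-ol (racemic) | OC(C(Br)Br)c1c(OCc2ccccc2)cc(OCOC)cc1OCc1ccccc1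
F8 | step 4 | 1-[2,6-bis(benzyloxy)-4-(methoxymethoxy)phenyl]-2,2-dibromoethan-1-one | O=C(C(Br)Br)c1c(OCc2ccccc2)cc(OCOC)cc1OCc1ccccc1
F9 | step 4 | lithium 1-[2,6-bis(benzyloxy)-4-(methoxymethoxy)phenyl]-2,2-dibromoethen-1-olate | [Li+].[O-]C(=C(Br)Br)c1c(OCc2ccccc2)cc(OCOC)cc1OCc1ccccc1
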